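**Retrosynthetic overview**
- The diol comes last: hydride opening of a 2,2-disubstituted epoxide at CH2 (this makes the C4′ methyl). The epoxide comes from Sharpless epoxidation of a (3′R) 2-substituted allylic alcohol, itself from CBS reduction of an α-methylene ketone.
- The ketone is assembled by carbonylative coupling of a C2′ alkylzinc on the ring fragment with the enol triflate of (E)-geranylacetone, which brings C4′–C13′ and both trisubstituted olefins.
- The acrylate is made by Markovnikov methoxycarbonylation of a 2-ethynyl-oxane.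
- The only ring (the oxane) is closed by acetylide addition to a seven-membered lactone and axial hydride reduction of the six-membered hemiketal (2,5-trans).
- The lactone comes from enantioselective Baeyer–Villiger desymmetrisation of 4-(hydroxymethyl)cyclohexanone, made from 4-hydroxybenzyl alcohol; the arene carbons become C2–C5, C1′ and C2′, the benzylic carbon becomes C6.

Assumptions: ring atoms are O1, C2 (acrylate), C5 (side chain); primed locants run along the side chain from C1′ on C5. The ligand antipode in step 3 is not assigned in advance; the sense for this substrate is not known to me, so whichever gives (R)-4 in a test run is used. Commercial isomerically pure (E)-geranylacetone is used.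

Step 1
Reactants: 1 4-(hydroxymethyl)phenol (4-hydroxybenzyl alcohol)
Product: 2 4-(hydroxymethyl)cyclohexan-1-ol (cis/trans mixture)
Conditions: H2 (4 bar), 5 % Rh/Al2O3, EtOH, 25 °C
Reagents that add atoms: none
Why: Arene hydrogenation on rhodium saturates the phenol ring with little hydrogenolysis of the benzylic C–O bond; both diastereomers give the same ketone, so the new centres do not matter.

Step 2
Reactants: 2 4-(hydroxymethyl)cyclohexan-1-ol
Product: 3 4-(hydroxymethyl)cyclohexan-1-one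
Conditions: aq. NaOCl (1.1 equiv), AcOH, 20 °C
Reagents that add atoms: none
Why: Stevens hypochlorite oxidation takes the secondary alcohol much faster than the primary one and gives the achiral, mirror-symmetric ketone.

Step 3
Reactants: 3 4-(hydroxymethyl)cyclohexan-1-one
Product: 4 (5R)-5-(hydroxymethyl)oxepan-2-one
Conditions: Sc(OTf)3 (5 mol %), C2-symmetric 1,1′-(propane-1,3-diyl)bis[N-(2,6-diisopropylphenyl)piperidine-2-carboxamide] 1,1′-dioxide (6 mol %, as the single enantiomer that gives (R)-4), 3-ClC6H4CO3H (1.2 equiv), EtOAc, −20 °C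
Reagents that add atoms: 3-chloroperoxybenzoic acid, O=C(OO)c1cccc(Cl)c1
Why: Catalytic enantioselective Baeyer–Villiger oxidation: the chiral Sc–N,N′-dioxide complex lets only one of the two enantiotopic α-CH2 groups migrate in the Criegee adduct, which breaks the mirror symmetry and sets C5 ((R) in 4, (S) in the target by CIP change); any translactonisation to the six-membered hydroxy lactone is harmless because both isomers give 5.

Step 4
Reactants: 4 (5R)-5-(hydroxymethyl)oxepan-2-one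
Product: 5 (5R)-2-ethynyl-5-(2-hydroxyethyl)oxan-2-ol (anomer mixture)
Conditions: HC≡CMgBr (3.5 equiv), THF, −78 to −30 °C; aq. NH4Cl
Reagents that add atoms: ethynylmagnesium bromide, C#C[Mg]Br
Why: Acetylide addition to the lactone (Grignard acylation) stops at the ketone stage because the magnesium alkoxide of the CH2OH arm closes the six-membered hemiketal; C5 is untouched.

Step 5
Reactants: 5 (5R)-2-ethynyl-5-(2-hydroxyethyl)oxan-2-ol
Product: 6 2-[(3R,6R)-6-ethynyloxan-3-yl]ethan-1-ol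
Conditions: Et3SiH (5 equiv), BF3·OEt2 (3 equiv), CH2Cl2–MeCN, −40 °C
Reagents that add atoms: none
Why: Kishi-type ionic hydrogenation: BF3 ionises the hemiketal to the six-membered oxocarbenium ion and Et3SiH adds axially to the half-chair that keeps the C5 arm pseudo-equatorial, which gives the 2,5-trans ring (ethynyl equatorial, new centre (R)).

Step 6
Reactants: 6 2-[(3R,6R)-6-ethynyloxan-3-yl]ethan-1-ol
Product: 7 methyl 2-[(2R,5R)-5-(2-hydroxyethyl)oxan-2-yl]prop-2-enoate
Conditions: Pd(OAc)2 (2 mol %), 2-(diphenylphosphino)pyridine (8 mol %), MeSO3H (8 mol %), CO (20 bar), MeOH, 50 °C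
Reagents that add atoms: carbon monoxide, [C-]#[O+]; methanol, CO
Why: Drent-type Pd-catalysed Markovnikov methoxycarbonylation of a terminal alkyne gives the 2-substituted acrylate directly and touches no stereocentre.

Step 7
Reactants: 7 methyl 2-[(2R,5R)-5-(2-hydroxyethyl)oxan-2-yl]prop-2-enoate
Product: 8 methyl 2-[(2R,5R)-5-(2-iodoethyl)oxan-2-yl]prop-2-enoate
Conditions: I2, PPh3, imidazole, CH2Cl2, 0 °C
Reagents that add atoms: iodine, II
Why: Appel-type (Garegg–Samuelsson) iodination by SN2 on the alkoxyphosphonium salt converts the primary alcohol under neutral conditions that spare the acrylate.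

Step 8
Reactants: 9 (5E)-6,10-dimethylundeca-5,9-dien-2-one ((E)-geranylacetone)
Product: 10 (5E)-6,10-dimethylundeca-1,5,9-trien-2-yl trifluoromethanesulfonate
Conditions: KN(SiMe3)2, THF, −78 °C; PhNTf2, −78 to 0 °C
Reagents that add atoms: N-phenylbis(trifluoromethanesulfonyl)imide, O=S(=O)(N(c1ccccc1)S(=O)(=O)C(F)(F)F)C(F)(F)F
Why: Kinetic deprotonation of the methyl ketone at CH3 and O-triflation of the enolate give the 1,1-disubstituted alkenyl triflate and leave the (E)-olefin untouched.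

Step 9
Reactants: 8 methyl 2-[(2R,5R)-5-(2-iodoethyl)oxan-2-yl]prop-2-enoate; 10 (5E)-6,10-dimethylundeca-1,5,9-trien-2-yl trifluoromethanesulfonate
Product: 12 methyl 2-[(2R,5R)-5-[(7E)-8,12-dimethyl-4-methylidene-3-oxotrideca-7,11-dien-1-yl]oxan-2-yl]prop-2-enoate, via alkylzinc iodide 11 (not isolated)
Conditions: Zn dust, LiCl, THF, 40 °C; then 10, Pd(PPh3)4 (5 mol %), CO (3 bar), THF–NMP, 40 °C
Reagents that add atoms: carbon monoxide, [C-]#[O+]
Why: Zinc insertion into the primary iodide followed by Pd-catalysed carbonylative Negishi coupling (acylpalladium from the alkenyl triflate and CO, transmetalation, reductive elimination) builds the C2′–C3′(=O)–C4′(=CH2) enone; the alkylzinc tolerates the ester.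

Step 10
Reactants: 12 methyl 2-[(2R,5R)-5-[(7E)-8,12-dimethyl-4-methylidene-3-oxotrideca-7,11-dien-1-yl]oxan-2-yl]prop-2-enoate
Product: 13 methyl 2-[(2R,5S)-5-[(3R,7E)-3-hydroxy-8,12-dimethyl-4-methylidenetrideca-7,11-dien-1-yl]oxan-2-yl]prop-2-enoate
Conditions: (S)-1-methyl-3,3-diphenyltetrahydro-1H,3H-pyrrolo[1,2-c][1,3,2]oxazaborole (0.2 equiv), catecholborane (1.5 equiv), toluene, −78 °C
Reagents that add atoms: none
Why: Corey–Bakshi–Shibata reduction: the (S)-oxazaborolidine treats the alkenyl group as the large substituent and delivers hydride 1,2 to give the (3′R) allylic alcohol under catalyst control (the C5 descriptor changes by CIP only).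

Step 11
Reactants: 13 methyl 2-[(2R,5S)-5-[(3R,7E)-3-hydroxy-8,12-dimethyl-4-methylidenetrideca-7,11-dien-1-yl]oxan-2-yl]prop-2-enoate
Product: 15 2-[(2R,5S)-5-[(3R)-3-{(2S)-2-[(3E)-4,8-dimethylnona-3,7-dien-1-yl]oxiran-2-yl}-3-hydroxypropyl]oxan-2-yl]prop-2-enoic acid, via epoxy ester 14 (not isolated)
Conditions: Ti(OiPr)4 (10 mol %), diisopropyl D-(−)-tartrate (12 mol %), t-BuOOH (1.5 equiv), 4 Å MS, CH2Cl2, −20 °C; then LiOH, THF–MeOH–H2O, 0 °C; 1 M HCl to pH 4
Reagents that add atoms: tert-butyl hydroperoxide, CC(C)(C)OO; lithium hydroxide, [Li+].[OH-]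
Why: Sharpless epoxidation of a 2-substituted secondary allylic alcohol: D-tartrate is matched with the (3′R) alcohol and gives the erythro epoxy alcohol, which sets C4′ (the trisubstituted olefins and the acrylate are not epoxidised); LiOH then saponifies the ester, and Payne rearrangement is blocked at the fully substituted epoxide carbon.

Step 12
Reactants: 15 2-[(2R,5S)-5-[(3R)-3-{(2S)-2-[(3E)-4,8-dimethylnona-3,7-dien-1-yl]oxiran-2-yl}-3-hydroxypropyl]oxan-2-yl]prop-2-enoic acid
Product: 16 2-[(2R,5S)-5-[(3R,4R,7E)-3,4-dihydroxy-4,8,12-trimethyltrideca-7,11-dien-1-yl]oxan-2-yl]prop-2-enoic acid (target)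
Conditions: LiBHEt3 (5 equiv), THF, 0 °C to rt; H2O, then 1 M HCl to pH 4
Reagents that add atoms: none
Why: Super-Hydride opens the epoxide by SN2 at CH2, which becomes the C4′ methyl with the C4′–O bond retained, while the lithium carboxylate of the acrylic acid is inert to the reagent; this gives the (3′R,4′R) diol.

**Compound list**
1 | 4-(hydroxymethyl)phenol | OCc1ccc(O)cc1 | starting material
2 | 4-(hydroxymethyl)cyclohexan-1-ol (cis/trans) | OCC1CCC(O)CC1 | intermediate
3 | 4-(hydroxymethyl)cyclohexan-1-one | OCC1CCC(=O)CC1 | intermediate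
4 | (5R)-5-(hydroxymethyl)oxepan-2-one | O=C1CC[C@@H](CO)CCO1 | intermediate
5 | (5R)-2-ethynyl-5-(2-hydroxyethyl)oxan-2-ol | C#CC1(O)CC[C@H](CCO)CO1 | intermediate
6 | 2-[(3R,6R)-6-ethynyloxan-3-yl]ethan-1-ol | C#C[C@H]1CC[C@H](CCO)CO1 | intermediate
7 | methyl 2-[(2R,5R)-5-(2-hydroxyethyl)oxan-2-yl]prop-2-enoate | C=C(C(=O)OC)[C@H]1CC[C@H](CCO)CO1 | intermediate
8 | methyl 2-[(2R,5R)-5-(2-iodoethyl)oxan-2-yl]prop-2-enoate | C=C(C(=O)OC)[C@H]1CC[C@H](CCI)CO1 | intermediate
9 | (5E)-6,10-dimethylundeca-5,9-dien-2-one | CC(=O)CC/C=C(\C)CCC=C(C)C | starting material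
10 | (5E)-6,10-dimethylundeca-1,5,9-trien-2-yl trifluoromethanesulfonate | C=C(OS(=O)(=O)C(F)(F)F)CC/C=C(\C)CCC=C(C)C | intermediate
11 | {2-[(3R,6R)-6-(3-methoxy-3-oxoprop-1-en-2-yl)oxan-3-yl]ethyl}(iodo)zinc | C=C(C(=O)OC)[C@H]1CC[C@H](CC[Zn]I)CO1 | intermediate
12 | methyl 2-[(2R,5R)-5-[(7E)-8,12-dimethyl-4-methylidene-3-oxotrideca-7,11-dien-1-yl]oxan-2-yl]prop-2-enoate | C=C(C(=O)OC)[C@H]1CC[C@H](CCC(=O)C(=C)CC/C=C(\C)CCC=C(C)C)CO1 | intermediate
13 | methyl 2-[(2R,5S)-5-[(3R,7E)-3-hydroxy-8,12-dimethyl-4-methylidenetrideca-7,11-dien-1-yl]oxan-2-yl]prop-2-enoate | C=C(C(=O)OC)[C@H]1CC[C@H](CC[C@@H](O)C(=C)CC/C=C(\C)CCC=C(C)C)CO1 | intermediate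
14 | methyl 2-[(2R,5S)-5-[(3R)-3-{(2S)-2-[(3E)-4,8-dimethylnona-3,7-dien-1-yl]oxiran-2-yl}-3-hydroxypropyl]oxan-2-yl]prop-2-enoate | C=C(C(=O)OC)[C@H]1CC[C@H](CC[C@@H](O)[C@]2(OC2)CC/C=C(\C)CCC=C(C)C)CO1 | intermediate
15 | 2-[(2R,5S)-5-[(3R)-3-{(2S)-2-[(3E)-4,8-dimethylnona-3,7-dien-1-yl]oxiran-2-yl}-3-hydroxypropyl]oxan-2-yl]prop-2-enoic acid | C=C(C(=O)O)[C@H]1CC[C@H](CC[C@@H](O)[C@]2(OC2)CC/C=C(\C)CCC=C(C)C)CO1 | intermediate
16 | 2-[(2R,5S)-5-[(3R,4R,7E)-3,4-dihydroxy-4,8,12-trimethyltrideca-7,11-dien-1-yl]oxan-2-yl]prop-2-enoic acid | C=C(C(=O)O)[C@H]1CC[C@H](CC[C@@H](O)[C@](C)(O)CC/C=C(\C)CCC=C(C)C)CO1 | target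

**Step count and risk**
Total step count: 12. Longest linear sequence: 11 (steps 1–7 and 9–12; step 8 is the side branch).

Most likely to fail, step 3 (ee of the Baeyer–Villiger oxidation on a ketone with a free hydroxyl). The fallback sets out from ketone 3 and comes back at hemiketal 5. Ketone 3 is deprotonated under in-situ-quench conditions with lithium bis[(S)-1-phenylethyl]amide and Me3SiCl (THF, −78 °C; the hydroxyl is silylated in the same flask; amide antipode chosen for the (4R) product) to give trimethyl({(4R)-4-[(trimethylsilyloxy)methyl]cyclohex-1-en-1-yl}oxy)silane F1. Ozonolysis of the enol ether double bond with NaBH4 work-up and acidification gives (4R)-6-hydroxy-4-(hydroxymethyl)hexanoic acid F2, which closes to (5R)-5-(2-hydroxyethyl)oxan-2-one F3. F3 takes up HC≡CMgBr under the conditions of step 4 and gives 5.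

Second, step 9 (carbonylative coupling; direct coupling without CO insertion may compete). The fallback sets out from alcohol 7 and comes back at enone 12. Dess–Martin periodinane oxidises 7 to methyl 2-[(2R,5R)-5-(2-oxoethyl)oxan-2-yl]prop-2-enoate F4. Wittig reaction with Ph3P=CHOMe gives methyl 2-[(2R,5R)-5-(3-methoxyprop-2-en-1-yl)oxan-2-yl]prop-2-enoate F5, and aqueous HCl hydrolyses it to methyl 2-[(2R,5R)-5-(3-oxopropyl)oxan-2-yl]prop-2-enoate F6. Nozaki–Hiyama–Kishi coupling of F6 with triflate 10 (CrCl2, NiCl2 cat., DMF) gives the C3′-epimeric methyl 2-[(2R,5S)-5-[(7E)-3-hydroxy-8,12-dimethyl-4-methylidenetrideca-7,11-dien-1-yl]oxan-2-yl]prop-2-enoate F7, and Dess–Martin oxidation of F7 gives 12.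

Third, step 12 (hydride opening beside an acrylate carboxylate, on an acid-sensitive epoxy acid). The fallback sets out from epoxy ester 14, isolated by leaving out the LiOH stage of step 11, and comes back at 16. LiAlH4 (Et2O, −20 °C) opens the epoxide at CH2 and reduces the ester to 2-[(2R,5S)-5-[(3R,4R,7E)-3,4-dihydroxy-4,8,12-trimethyltrideca-7,11-dien-1-yl]oxan-2-yl]prop-2-en-1-ol F8. MnO2 oxidises only the primary allylic alcohol to 2-[(2R,5S)-5-[(3R,4R,7E)-3,4-dihydroxy-4,8,12-trimethyltrideca-7,11-dien-1-yl]oxan-2-yl]prop-2-enal F9, and Pinnick oxidation (NaClO2, NaH2PO4, 2-methylbut-2-ene) gives 16.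

**Further compounds**
F1 | step 3 | trimethyl({(4R)-4-[(trimethylsilyloxy)methyl]cyclohex-1-en-1-yl}oxy)silane | C[Si](C)(C)OC[C@@H]1CCC(O[Si](C)(C)C)=CC1
F2 | step 3 | (4R)-6-hydroxy-4-(hydroxymethyl)hexanoic acid | OC(=O)CC[C@H](CCO)CO
F3 | step 3 | (5R)-5-(2-hydroxyethyl)oxan-2-one | O=C1CC[C@H](CCO)CO1
F4 | step 9 | methyl 2-[(2R,5R)-5-(2-oxoethyl)oxan-2-yl]prop-2-enoate | C=C(C(=O)OC)[C@H]1CC[C@H](CC=O)CO1
F5 | step 9 | methyl 2-[(2R,5R)-5-(3-methoxyprop-2-en-1-yl)oxan-2-yl]prop-2-enoate (E/Z mixture) | C=C(C(=O)OC)[C@H]1CC[C@H](CC=COC)CO1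
F6 | step 9 | methyl 2-[(2R,5R)-5-(3-oxopropyl)oxan-2-yl]prop-2-enoate | C=C(C(=O)OC)[C@H]1CC[C@H](CCC=O)CO1
F7 | step 9 | methyl 2-[(2R,5S)-5-[(7E)-3-hydroxy-8,12-dimethyl-4-methylidenetrideca-7,11-dien-1-yl]oxan-2-yl]prop-2-enoate (C3′ epimers) | C=C(C(=O)OC)[C@H]1CC[C@H](CCC(O)C(=C)CC/C=C(\C)CCC=C(C)C)CO1
F8 | step 12 | 2-[(2R,5S)-5-[(3R,4R,7E)-3,4-dihydroxy-4,8,12-trimethyltrideca-7,11-dien-1-yl]oxan-2-yl]prop-2-en-1-ol | C=C(CO)[C@H]1CC[C@H](CC[C@@H](O)[C@](C)(O)CC/C=C(\C)CCC=C(C)C)CO1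
F9 | step 12 | 2-[(2R,5S)-5-[(3R,4R,7E)-3,4-dihydroxy-4,8,12-trimethyltrideca-7,11-dien-1-yl]oxan-2-yl]prop-2-enal | C=C(C=O)[C@H]1CC[C@H](CC[C@@H](O)[C@](C)(O)CC/C=C(\C)CCC=C(C)C)CO1
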